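## Analysis of the target

Lespecyrtin E4 (18) is a pterocarpan. Benzene ring A and pyran ring B form a chroman, benzene ring D and dihydrofuran ring C form a dihydrobenzofuran, and the two bicycles share the C6a–C11a bond. A 2,2-dimethyl-2H-pyran is fused to ring A at C2–C3 (oxygen on C3, linear fusion) and a second one to ring D at C7–C8 (oxygen on C8). Ring D is hexasubstituted: C6b (to C6a), C7 (pyran carbon), C8 (pyran oxygen), C9 (OH), C10 (prenyl) and C10a (O11). The two stereocentres C6a and C11a are both R with cis hydrogens; a trans B/C fusion is too strained to exist, so fixing one centre fixes the other. The sensitive groups are: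

- the C11a–O11 benzylic aryl ether, whose cation is stabilised by O5 (ortho) and by the oxygen on C3 (para);
- the ortho-prenylphenol at C9/C10, which closes to a chroman with acid;
- three alkenes, which exclude peracids, halogen electrophiles and hydrogenation late in the route;
- the electron-rich, hydroquinone-type ring D.

The synthesis is hard for three reasons: six different substituents must be placed on ring D without regiochemical ambiguity, the ring A pyran must be linear and not angular, and C11a must be set at a carbon that ionises easily. The strategy rests on C6a–C6b being the only carbon–carbon bond between the chroman and ring D. When it is cut, a C11a aryl ether remains in which the C6a hydrogen cis to O11 can be reached by a palladium on C6b through a six-membered cycle (Pd, C6b, C10a, O11, C11a, C6a).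

## Retrosynthetic reasoning

**18 to 17.** The C9 phenol is carried as a methoxymethyl ether until the end. A free phenol next to the prenyl group would interfere with the etherification and with the basic, hot palladium step. The acetal survives peracid, base, 150 °C and palladium, and should leave under acid mild enough for the prenylphenol and the benzylic ether.

**17 to 16 (key disconnection).** The C6a–C6b bond is cut. This is the only C–C bond between the two halves, so the precursor 16 is simply an aryl ether of a chromanol and a bromophenol, with every substituent of ring D already in place. The forward reaction must put palladium on C6b, cleave the C6a–H cis to O11 and form the bond; this closes ring C and creates C6a from C11a in one operation. The cis hydrogen is not the only C–H within reach. The aromatic C1–H of ring A could be palladated through a seven-membered cycle and would close a six-membered ring. The choice of this disconnection therefore depends on features of 16 that disfavour that path: the biaryl bond C1–C6b would be flanked by the pyran rings on C2 and C7, and the smaller palladacycle is preferred.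

**16 to 6 and 15.** The C11a–O11 bond is cut. The other ether bond (O11–C10a) would require O-arylation with a hexasubstituted aryl halide next to the bromide, which is not realistic. Substitution at C11a by the phenol 15 with inversion needs the (S)-alcohol 6. The forward reaction has to favour direct displacement over ionisation of this very electron-rich benzylic position.

**6 to 1 (ring A).** The alcohol 6 comes from ketone 5 by enantioselective hydride transfer; formate is used as the hydride source so that the chromene alkene is not exposed to a borane. The pyran double bond of 5 is taken back to the saturated ring in 4. A propargyl ether rearrangement on a chromanone phenol of this series would deliver the pyran carbon mainly to the position between the two oxygens and give the angular isomer. A Friedel–Crafts acylation on the saturated chromanol 2 instead goes para to the ring oxygen and fixes the linear pattern. Ring B of 4 is cut at the aryl–carbonyl bond and at O5–C6 (a three-carbon chloro acid on 2), and 2 is the acid-mediated annulation product of resorcinol (1) with a C5 diene.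

**15 to 13 (ring D, pericyclic part).** Two bonds are cut by retro-sigmatropic logic: C10–prenyl and C7–pyran carbon. The prenyl group comes from a 1,1-dimethylallyl ether on the C10a oxygen and the pyran from a 1,1-dimethylpropargyl ether on the C8 oxygen. In 13 each ether has only one free ortho position (the other bears Br or the acetal oxygen), so one heating should place both carbon substituents without any regiochemical choice. The Claisen rearrangement also liberates the C10a phenol needed for the coupling, so no extra protecting group is spent on it.

**13 to 7 (ring D, oxygenation pattern).** The three oxygens and the bromine are traced to 5-bromo-2,4-dihydroxybenzaldehyde (7). Its 4-hydroxyl (more acidic, not chelated) becomes the C10a oxygen, its chelated 2-hydroxyl the C9 oxygen, its bromine is already on C6b, and the formyl carbon becomes the C8 oxygen by Baeyer–Villiger oxidation (9 to 11). The bromine is bought, not introduced, because electrophilic bromination would not tolerate the alkenes. The first tertiary ether is carried as the alkyne (8, 9, 11) through the peracid step and is reduced to the alkene (12) before the second alkyne is attached (13). This keeps the peracid away from any alkene and makes the two tertiary ethers chemically different.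

## Alternatives that were turned down

**Alternative 1: tethered ketene–ynol ether benzannulation.**
- Disconnection: ring D is cut at C6b–C10a, C9–C10 and C8–C9, back to A2, a cis-3,4-disubstituted chroman with a diazo enone arm on C6a and a prenyl-substituted alkynyl ether on O11.
- Forward key step: irradiation of A2 triggers Wolff rearrangement; the resulting ketene adds across the tethered ynol ether, and four-electron ring opening, six-electron closure and tautomerisation give A1 with rings C and D formed (Danheiser-type benzannulation). Heating A1 would then close the C7–C8 pyran and give 18 with no deprotection.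
- For: every ring D substituent is placed by connectivity; three bonds and two rings form in one step; no aryl halide, no metal, and the C9 phenol arises free. On ring D regiocontrol and on the end game it is stronger than the chosen route.
- Against: A2 must already contain both stereocentres, so the key step creates none. An ynol ether on the ionisation-prone C11a oxygen needs strong-base chemistry and is acid-labile. Diazo transfer to a β-alkoxy enone, photolysis beside a styrene-type chromophore, and interception of the ketene by the prenyl alkene are each uncertain. The sequence is linear and long.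
- Comparison: the chosen strategy obtains the same regiochemical certainty cheaply from aldehyde 7, joins two stable fragments late, and forms C6a in the key step instead of requiring it beforehand.

**Alternative 2: Dötz benzannulation on a chroman alkyne.**
- Disconnection: ring D is cut at C7–C8, C6b–C10a and C10–C10a, back to the C6a ethynyl chroman A4 and the Cr(CO)5 alkenyl(methoxy)carbene complex A5.
- Forward key step: thermal reaction of A4 with A5 inserts the alkyne and one CO and gives the 4-methoxyphenol A3 after demetalation.
- For: convergent, a well-understood reaction with few competing pathways, and the larger alkyne substituent reliably ends up next to the new phenol, which is then placed to close ring C. On reliability of the key reaction it is at least as strong as the chosen route.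
- Against: ring D emerges with OMe on C8 and H on C7, so the C8 oxygen must be demethylated selectively beside an acetal and a prenyl group, and the pyran must then be built. A4 needs both stereocentres set in advance. A5 is a stoichiometric chromium reagent with a sensitive α-alkoxy alkenyl group. Ring C closure and pyran construction add four or more steps after the key step.
- Comparison: the chosen strategy closes ring C on a ring D that is already complete, so only one step follows the key step.

**Alternative 3: twofold quinone methide oxa-6π closure.**
- Disconnection: both pyran rings are cut at once (two C–C and two O–C bonds), back to the pterocarpan dialdehyde A7 and the Grignard reagent A8.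
- Forward key step: A8 adds to both aldehydes of A7; dehydration of the two allylic alcohols to ortho-quinone methides and oxa-6π closure give A6.
- For: both pyrans are made in one operation with regiochemistry fixed by the formyl groups, and no thermal Claisen step is needed. On step economy for the pyrans it is stronger than the chosen route, which builds them separately.
- Against: the pterocarpan core of A7, with its prenyl group, two phenols and two regiodefined aldehydes, still has to be made, so the main problem is only postponed. Formylation of ring A at C2 and not C4 is the same linear/angular question again. The last step must cleave a C9 methyl ether beside a prenyl group, two chromenes and the benzylic ether, which is much harsher than removing an acetal.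
- Comparison: the chosen strategy installs each pyran in a simple fragment where only one position is open, and ends with a mild deprotection.

Key step: step 12

Assumption: pterocarpan locants (O5, C6, C6a, C6b, C7–C10, C10a, O11, C11a, C11b, C1–C4, C4a) are used for 16–18 and for the corresponding atoms of the fragments; 7 is taken as a purchasable compound.

## Route

Step 1
Reactants: 1 resorcinol
Product: 2 2,2-dimethylchroman-7-ol
Conditions: isoprene, H3PO4 (85%), toluene, 30–35 °C, resorcinol in excess
Reagents that add atoms: isoprene, C=CC(C)=C
Why: Acid-mediated Friedel–Crafts prenylation and ring closure (chroman annulation): the prenyl cation alkylates resorcinol at C4 and the neighbouring hydroxyl adds to the tertiary cation. Excess resorcinol limits double annulation, and the 5-hydroxy isomer from attack between the hydroxyls should be the minor, separable product.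

Step 2
Reactants: 2 2,2-dimethylchroman-7-ol
Product: 4 8,8-dimethyl-2,3,6,7-tetrahydro-4H,8H-pyrano[3,2-g]chromen-4-one, via chloroketone 3 (not isolated)
Conditions: 3-chloropropanoic acid, TfOH, 80 °C; then 2 M NaOH, 0 °C to rt
Reagents that add atoms: 3-chloropropanoic acid, OC(=O)CCCl
Why: Friedel–Crafts acylation followed by intramolecular Williamson-type closure through the phenoxide. Acylation should go to C6 (ortho to the hydroxyl, para to the ring oxygen) and not to the crowded C8 between two oxygens, which fixes the linear fusion.

Step 3
Reactants: 4 8,8-dimethyl-2,3,6,7-tetrahydro-4H,8H-pyrano[3,2-g]chromen-4-one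
Product: 5 8,8-dimethyl-2,3-dihydro-4H,8H-pyrano[3,2-g]chromen-4-one
Conditions: DDQ, 1,4-dioxane, reflux
Reagents that add atoms: none
Why: DDQ dehydrogenation of a 2,2-dimethylchroman to the 2H-chromene: hydride abstraction at the benzylic carbon is assisted by the ortho and para oxygens, and proton loss from the adjacent methylene gives the alkene. The enolisable chromanone ring should react more slowly.

Step 4
Reactants: 5 8,8-dimethyl-2,3-dihydro-4H,8H-pyrano[3,2-g]chromen-4-one
Product: 6 (4S)-8,8-dimethyl-3,4-dihydro-2H,8H-pyrano[3,2-g]chromen-4-ol
Conditions: RuCl(p-cymene)[(S,S)-TsDPEN] (cat.), HCO2H/Et3N (5:2), EtOAc, 30 °C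
Reagents that add atoms: none
Why: Noyori–Ikariya asymmetric transfer hydrogenation: the (S,S)-catalyst delivers hydride to the ketone face that gives the (S)-alcohol, as for chroman-4-one itself, and this sets the centre that becomes C11a. Formate does not touch the chromene alkene, which a borane could hydroborate.

Step 5
Reactants: 7 5-bromo-2,4-dihydroxybenzaldehyde
Product: 8 5-bromo-2-hydroxy-4-[(2-methylbut-3-yn-2-yl)oxy]benzaldehyde
Conditions: 3-chloro-3-methylbut-1-yne, DBU, CuCl2·2H2O (cat.), MeCN, 0 °C
Reagents that add atoms: 3-chloro-3-methylbut-1-yne, CC(C)(Cl)C#C
Why: Copper-catalysed O-propargylation of a phenol with a tertiary propargylic chloride. The 4-hydroxyl (para to CHO, ortho to Br) is the more acidic and is alkylated, while the 2-hydroxyl stays hydrogen-bonded to the aldehyde.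

Step 6
Reactants: 8 5-bromo-2-hydroxy-4-[(2-methylbut-3-yn-2-yl)oxy]benzaldehyde
Product: 9 5-bromo-2-(methoxymethoxy)-4-[(2-methylbut-3-yn-2-yl)oxy]benzaldehyde
Conditions: MOMCl, i-Pr2NEt, CH2Cl2, 0 °C to rt
Reagents that add atoms: chloromethyl methyl ether, COCCl
Why: Acetal protection (methoxymethyl ether formation) of the remaining phenol under basic conditions; aldehyde, bromide and alkyne are inert.

Step 7
Reactants: 9 5-bromo-2-(methoxymethoxy)-4-[(2-methylbut-3-yn-2-yl)oxy]benzaldehyde
Product: 11 5-bromo-2-(methoxymethoxy)-4-[(2-methylbut-3-yn-2-yl)oxy]phenol, via aryl formate 10 (not isolated)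
Conditions: mCPBA, CH2Cl2, 0 °C to rt; then K2CO3 (cat.), MeOH, 0 °C
Reagents that add atoms: 3-chloroperoxybenzoic acid, OOC(=O)c1cccc(Cl)c1
Why: Baeyer–Villiger (Dakin-type) oxidation: the electron-rich 2,4-dioxygenated aryl group migrates in the Criegee intermediate, and the formate is removed by methanolysis. No alkene is present yet and the terminal alkyne does not react with the peracid.

Step 8
Reactants: 11 5-bromo-2-(methoxymethoxy)-4-[(2-methylbut-3-yn-2-yl)oxy]phenol
Product: 12 5-bromo-2-(methoxymethoxy)-4-[(2-methylbut-3-en-2-yl)oxy]phenol
Conditions: H2 (1 atm), Pd/CaCO3 poisoned with Pb(OAc)2, quinoline, EtOAc, rt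
Reagents that add atoms: none
Why: Lindlar semihydrogenation of the terminal alkyne to the 1,1-dimethylallyl ether. The poisoned catalyst at 1 atm should spare the aryl bromide and stop at the alkene if hydrogen uptake is followed.

Step 9
Reactants: 12 5-bromo-2-(methoxymethoxy)-4-[(2-methylbut-3-en-2-yl)oxy]phenol
Product: 13 1-bromo-4-(methoxymethoxy)-2-[(2-methylbut-3-en-2-yl)oxy]-5-[(2-methylbut-3-yn-2-yl)oxy]benzene
Conditions: 3-chloro-3-methylbut-1-yne, DBU, CuCl2·2H2O (cat.), MeCN, 0 °C
Reagents that add atoms: 3-chloro-3-methylbut-1-yne, CC(C)(Cl)C#C
Why: Copper-catalysed O-propargylation as in step 5, on the only free hydroxyl (the future C8 oxygen). The temperature is kept at 0 °C so that the 1,1-dimethylallyl ether does not rearrange.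

Step 10
Reactants: 13 1-bromo-4-(methoxymethoxy)-2-[(2-methylbut-3-en-2-yl)oxy]-5-[(2-methylbut-3-yn-2-yl)oxy]benzene
Product: 15 5-bromo-8-(methoxymethoxy)-2,2-dimethyl-7-(3-methylbut-2-en-1-yl)-2H-chromen-6-ol, via prenylphenol propargyl ether 14 (not isolated)
Conditions: PhNEt2, 150 °C, argon
Reagents that add atoms: none
Why: Two thermal sigmatropic sequences in one heating: aromatic Claisen rearrangement of the 1,1-dimethylallyl ether to its only free ortho position (the other bears Br) gives the C-prenyl phenol, and propargyl Claisen rearrangement of the other ether to its only free ortho position, then [1,5]-hydrogen shift and oxa-6π electrocyclisation, gives the 2,2-dimethylchromene. The amine solvent suppresses acid-catalysed cyclisation of the ortho-prenylphenol.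

Step 11
Reactants: 6 (4S)-8,8-dimethyl-3,4-dihydro-2H,8H-pyrano[3,2-g]chromen-4-ol; 15 5-bromo-8-(methoxymethoxy)-2,2-dimethyl-7-(3-methylbut-2-en-1-yl)-2H-chromen-6-ol
Product: 16 (4R)-4-{[5-bromo-8-(methoxymethoxy)-2,2-dimethyl-7-(3-methylbut-2-en-1-yl)-2H-chromen-6-yl]oxy}-8,8-dimethyl-3,4-dihydro-2H,8H-pyrano[3,2-g]chromene
Conditions: PPh3, DIAD, toluene, −20 to 0 °C
Reagents that add atoms: none
Why: Mitsunobu etherification with inversion at the carbinol carbon should turn the (S)-alcohol into the (R)-aryl ether. The ortho-bromophenol is acidic enough to protonate the betaine, ring D has no free carbon for C-alkylation, and low temperature in toluene is chosen to hold back ionisation of the oxyphosphonium salt.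

Step 12
Reactants: 16 (4R)-4-{[5-bromo-8-(methoxymethoxy)-2,2-dimethyl-7-(3-methylbut-2-en-1-yl)-2H-chromen-6-yl]oxy}-8,8-dimethyl-3,4-dihydro-2H,8H-pyrano[3,2-g]chromene
Product: 17 (6aR,11aR)-9-O-(methoxymethyl) Lespecyrtin E4 (cis-pterocarpan with 2,2-dimethyl-2H-pyran rings fused at C2–C3, oxygen on C3, and at C7–C8, oxygen on C8; OCH2OCH3 on C9; prenyl on C10)
Conditions: Pd(OAc)2 (10 mol %), PCy3·HBF4 (20 mol %), CsOPiv (50 mol %), Cs2CO3, mesitylene, 140 °C
Reagents that add atoms: none
Why: Zerovalent palladium formed from Pd(OAc)2 and PCy3 inserts into the C6b–Br bond, bromide is exchanged for pivalate, and the bound pivalate removes the C6a hydrogen cis to O11 while the Pd–C6a bond forms (concerted metalation–deprotonation), giving a six-membered palladacycle (Pd, C6b, C10a, O11, C11a, C6a). Reductive elimination from this divalent palladium aryl alkyl forms C6a–C6b and returns zerovalent palladium, while Cs2CO3 takes up HBr and regenerates pivalate. The closest known reaction type is the palladium/pivalate intramolecular C(sp3)–H arylation of 2-bromoaryl alkyl ethers and anilides to dihydrobenzofurans and fused indolines. Ring C, the only ring closed, arises by C(sp2)–C(sp3) reductive elimination that contracts the six-membered palladacycle to the five-membered dihydrofuran. The new stereocentre C6a is controlled by C11a: only the hydrogen on the O11 face can be reached, metalation and reductive elimination both go with retention, and the 6-5 fusion can only be cis, so (11aR) should give (6aR). The step needs site selectivity against the aromatic C1–H of ring A (seven-membered palladacycle, six-membered ring) and the methine C11a–H, and chemoselectivity for C–Br over the three alkenes. The C1 pathway would build a biaryl bond flanked by the pyran rings on C2 and C7 (a bay-type clash) and needs O11 pseudoequatorial against the peri hydrogen, the C11a pathway can only end in a four-membered ring, and none of the di- or trisubstituted alkenes can reach the arylpalladium through a ring of normal size. β-Hydride loss from the C6a–Pd bond should be held back because the chelate keeps the C6 and C11a hydrogens away from a syn-coplanar position.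

Step 13
Reactants: 17 (6aR,11aR)-9-O-(methoxymethyl) Lespecyrtin E4
Product: 18 Lespecyrtin E4, (6aR,11aR)
Conditions: HCl (0.2 M) in MeOH/THF, 0 °C to rt
Reagents that add atoms: none
Why: Acid-catalysed acetal exchange (methoxymethyl ether cleavage) in methanol frees the C9 phenol. Dilute acid at or below room temperature is chosen because the ortho-prenylphenol, the chromenes and the C11a–O11 benzylic ether should tolerate it, and neither stereocentre is touched.

## Compound list

1 | resorcinol | Oc1cccc(O)c1 | starting material
2 | 2,2-dimethylchroman-7-ol | CC1(C)CCc2ccc(O)cc2O1 | intermediate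
3 | 3-chloro-1-(7-hydroxy-2,2-dimethylchroman-6-yl)propan-1-one | O=C(CCCl)c1cc2CCC(C)(C)Oc2cc1O | intermediate
4 | 8,8-dimethyl-2,3,6,7-tetrahydro-4H,8H-pyrano[3,2-g]chromen-4-one | O=C1CCOc2cc3OC(C)(C)CCc3cc12 | intermediate
5 | 8,8-dimethyl-2,3-dihydro-4H,8H-pyrano[3,2-g]chromen-4-one | O=C1CCOc2cc3OC(C)(C)C=Cc3cc12 | intermediate
6 | (4S)-8,8-dimethyl-3,4-dihydro-2H,8H-pyrano[3,2-g]chromen-4-ol | O[C@@H]1c2cc3c(cc2OCC1)OC(C)(C)C=C3 | intermediate
7 | 5-bromo-2,4-dihydroxybenzaldehyde | O=Cc1cc(Br)c(O)cc1O | starting material
8 | 5-bromo-2-hydroxy-4-[(2-methylbut-3-yn-2-yl)oxy]benzaldehyde | O=Cc1cc(Br)c(OC(C)(C)C#C)cc1O | intermediate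
9 | 5-bromo-2-(methoxymethoxy)-4-[(2-methylbut-3-yn-2-yl)oxy]benzaldehyde | O=Cc1cc(Br)c(OC(C)(C)C#C)cc1OCOC | intermediate
10 | 5-bromo-2-(methoxymethoxy)-4-[(2-methylbut-3-yn-2-yl)oxy]phenyl formate | O=COc1cc(Br)c(OC(C)(C)C#C)cc1OCOC | intermediate
11 | 5-bromo-2-(methoxymethoxy)-4-[(2-methylbut-3-yn-2-yl)oxy]phenol | Oc1cc(Br)c(OC(C)(C)C#C)cc1OCOC | intermediate
12 | 5-bromo-2-(methoxymethoxy)-4-[(2-methylbut-3-en-2-yl)oxy]phenol | Oc1cc(Br)c(OC(C)(C)C=C)cc1OCOC | intermediate
13 | 1-bromo-4-(methoxymethoxy)-2-[(2-methylbut-3-en-2-yl)oxy]-5-[(2-methylbut-3-yn-2-yl)oxy]benzene | C#CC(C)(C)Oc1cc(Br)c(OC(C)(C)C=C)cc1OCOC | intermediate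
14 | 6-bromo-3-(methoxymethoxy)-2-(3-methylbut-2-en-1-yl)-4-[(2-methylbut-3-yn-2-yl)oxy]phenol | C#CC(C)(C)Oc1cc(Br)c(O)c(CC=C(C)C)c1OCOC | intermediate
15 | 5-bromo-8-(methoxymethoxy)-2,2-dimethyl-7-(3-methylbut-2-en-1-yl)-2H-chromen-6-ol | CC(C)=CCc1c(OCOC)c2c(c(Br)c1O)C=CC(C)(C)O2 | intermediate
16 | (4R)-4-{[5-bromo-8-(methoxymethoxy)-2,2-dimethyl-7-(3-methylbut-2-en-1-yl)-2H-chromen-6-yl]oxy}-8,8-dimethyl-3,4-dihydro-2H,8H-pyrano[3,2-g]chromene | CC(C)=CCc1c(OCOC)c2c(c(Br)c1O[C@H]1c4cc5c(cc4OCC1)OC(C)(C)C=C5)C=CC(C)(C)O2 | intermediate
17 | (6aR,11aR)-9-O-(methoxymethyl) Lespecyrtin E4 | CC(C)=CCc1c(OCOC)c2c(c3c1O[C@H]1c4cc5c(cc4OC[C@@H]31)OC(C)(C)C=C5)C=CC(C)(C)O2 | intermediate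
18 | Lespecyrtin E4, (6aR,11aR) | CC(C)=CCc1c(O)c2c(c3c1O[C@H]1c4cc5c(cc4OC[C@@H]31)OC(C)(C)C=C5)C=CC(C)(C)O2 | target

## Step count and least certain steps

Total: 13 steps (4 to the ring A alcohol 6, 6 to the ring D phenol 15, 3 after convergence). Longest linear sequence: 9 steps (7 to 18, steps 5–13).

**Step 12 (key step).**
- What may go wrong: palladation of the aromatic C1–H of ring A in place of the C6a methylene, because aryl C–H bonds are intrinsically easier to cleave and the seven-membered palladacycle closes an unstrained six-membered ring. Protodebromination and thermal ionisation of the benzylic ether at 140 °C would add to the loss.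
- Fallback (from 5 and 15, rejoining at 18): the C6a–C6b bond is made by enolate arylation instead. Phenol 15 is capped with MOMCl/i-Pr2NEt to give the bis-acetal bromide F1. Palladium-catalysed α-arylation of ketone 5 with F1 (Pd2(dba)3, a bulky biarylphosphine, NaOt-Bu, toluene, 80 °C) gives the racemic 3-aryl chromanone F2. Transfer hydrogenation with RuCl(p-cymene)[(R,R)-TsDPEN] and HCO2H/Et3N under dynamic kinetic resolution (the centre next to the carbonyl epimerises through the enol) gives the cis-(3R,4R)-3-arylchroman-4-ol F3. Methanolic HCl then removes both acetals, and the C10a hydroxyl captures the C11a benzylic cation in the only possible cis sense, giving 18.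

**Step 11.**
- What may go wrong: ionisation of the oxyphosphonium salt of the doubly oxygen-activated benzylic alcohol, leading to erosion of enantiopurity and elimination to the 2H-chromene. This is made more likely because the phenoxide of 15 carries two ortho substituents and attacks slowly.
- Fallback (from 5, rejoining at 16): stereospecific substitution is given up and the enantiomers are separated. NaBH4 reduction of 5 gives the racemic alcohol F4. MsCl/Et3N at −20 °C converts it to the racemic chloride F5, which is used at once to alkylate the caesium phenoxide of 15 (Cs2CO3, DMF, 0 °C); the fully substituted ring D can only react on oxygen. Preparative chromatography on a chiral stationary phase separates 16 from its (4S)-enantiomer F6.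

**Step 10.**
- What may go wrong: loss of the tertiary allyl group as a diene instead of rearrangement, or acid-promoted cyclisation of the freshly formed ortho-prenylphenol during the longer heating needed for the propargyl ether.
- Fallback (from 12, rejoining at 15): the two events are separated and the pyran is made by condensation. Heating 12 at about 110 °C in toluene effects only the aromatic Claisen rearrangement and gives the prenylated hydroquinone F7. Condensation with 3-methylbut-2-enal (PhB(OH)2, AcOH cat., toluene, reflux) forms the chromene through an ortho-quinone methide and oxa-6π closure. Only the C8 hydroxyl has a free ortho carbon, so 15 should result.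

**Step 3.**
- What may go wrong: competing dehydrogenation of the chromanone ring to the chromone, or slow hydride abstraction because both ring oxygens are conjugated with the ketone.
- Fallback (from 4, rejoining at 5): radical benzylic bromination with NBS (AIBN, PhCF3, reflux) gives the benzylic bromide F8, and DBU-mediated elimination gives 5.

## Further compounds

F1 | step 12 | 5-bromo-6,8-bis(methoxymethoxy)-2,2-dimethyl-7-(3-methylbut-2-en-1-yl)-2H-chromene | CC(C)=CCc1c(OCOC)c2c(c(Br)c1OCOC)C=CC(C)(C)O2
F2 | step 12 | racemic 3-[6,8-bis(methoxymethoxy)-2,2-dimethyl-7-(3-methylbut-2-en-1-yl)-2H-chromen-5-yl]-8,8-dimethyl-2,3-dihydro-4H,8H-pyrano[3,2-g]chromen-4-one | CC(C)=CCc1c(OCOC)c2c(c(C3COc4cc5OC(C)(C)C=Cc5cc4C3=O)c1OCOC)C=CC(C)(C)O2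
F3 | step 12 | (3R,4R)-3-[6,8-bis(methoxymethoxy)-2,2-dimethyl-7-(3-methylbut-2-en-1-yl)-2H-chromen-5-yl]-8,8-dimethyl-3,4-dihydro-2H,8H-pyrano[3,2-g]chromen-4-ol (cis) | O[C@H]1c2cc3c(cc2OC[C@H]1c4c(OCOC)c(CC=C(C)C)c(OCOC)c5OC(C)(C)C=Cc45)OC(C)(C)C=C3
F4 | step 11 | racemic 8,8-dimethyl-3,4-dihydro-2H,8H-pyrano[3,2-g]chromen-4-ol | OC1CCOc2cc3OC(C)(C)C=Cc3cc12
F5 | step 11 | racemic 4-chloro-8,8-dimethyl-3,4-dihydro-2H,8H-pyrano[3,2-g]chromene | ClC1CCOc2cc3OC(C)(C)C=Cc3cc12
F6 | step 11 | (4S)-enantiomer of 16 | CC(C)=CCc1c(OCOC)c2c(c(Br)c1O[C@@H]1c4cc5c(cc4OCC1)OC(C)(C)C=C5)C=CC(C)(C)O2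
F7 | step 10 | 2-bromo-5-(methoxymethoxy)-6-(3-methylbut-2-en-1-yl)benzene-1,4-diol | Oc1cc(Br)c(O)c(CC=C(C)C)c1OCOC
F8 | step 3 | racemic 6-bromo-8,8-dimethyl-2,3,6,7-tetrahydro-4H,8H-pyrano[3,2-g]chromen-4-one | O=C1CCOc2cc3OC(C)(C)CC(Br)c3cc12
A1 | alternative 1 | 9-hydroxy-10-prenyl pterocarpan 8-(1,1-dimethylpropargyl) ether with the ring A pyran | CC(C)=CCc1c(O)c(OC(C)(C)C#C)cc3c1O[C@H]1c4cc5c(cc4OC[C@@H]31)OC(C)(C)C=C5
A2 | alternative 1 | cis-chroman with a diazo enone arm on C6a and a (5-methylhex-4-en-1-ynyl) ether on O11 | CC(C)=CCC#CO[C@H]1c2cc3c(cc2OC[C@H]1C(=[N+]=[N-])C(=O)/C=C/OC(C)(C)C#C)OC(C)(C)C=C3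
A3 | alternative 2 | 3-arylchroman with complete ring D oxygenation and prenyl group, silyl ether on the C11a oxygen | CC(C)(C)[Si](C)(C)O[C@H]1c2cc3C=CC(C)(C)Oc3cc2OC[C@H]1c1cc(OC)c(OCOC)c(CC=C(C)C)c1O
A4 | alternative 2 | C6a ethynyl chroman silyl ether | CC(C)(C)[Si](C)(C)O[C@H]1c2cc3C=CC(C)(C)Oc3cc2OC[C@H]1C#C
A5 | alternative 2 | pentacarbonyl[methoxy(1-(methoxymethoxy)-5-methylhexa-1,4-dienyl)carbene]chromium, Cr(CO)5 carbene complex | COC(=[Cr](=C=O)(=C=O)(=C=O)(=C=O)=C=O)C(OCOC)=CCC=C(C)C
A6 | alternative 3 | 9-O-methyl Lespecyrtin E4 | CC(C)=CCc1c(OC)c2c(c3c1O[C@H]1c4cc5c(cc4OC[C@@H]31)OC(C)(C)C=C5)C=CC(C)(C)O2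
A7 | alternative 3 | (6aR,11aR)-3,8-dihydroxy-9-methoxy-10-prenylpterocarpan-2,7-dicarbaldehyde | CC(C)=CCc1c(OC)c(O)c(C=O)c3c1O[C@H]1c4cc(C=O)c(O)cc4OC[C@@H]31
A8 | alternative 3 | 2-methylprop-1-enylmagnesium bromide | CC(C)=C[Mg]Br
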